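The oxane (O, C11, C12, C13, C14, C15; kalihinane numbering, decalin C1–C10) is opened last at its O–C15 bond. Oxygen on the dimethyl-bearing C15 lies anti to chlorine on C14, the imprint of anti addition across a prenyl C14=C15 alkene. One chloronium-triggered 6-endo etherification of the C11 tertiary alcohol therefore closes the ring, installs chlorine and sets C14. Its precursor is a cis-fused octalone (rings A and B) carrying a hydroxylated homoprenyl side chain at C7, made by intramolecular Diels–Alder reaction of a trienone; C7 and C11 come from (2S,3S)-epoxygeraniol. The C10 formamide follows by methyl addition to a sulfinyl ketimine.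

Key step: step 8

Remark on the chemistry: the anomeric centre of 9 and the secondary carbinol centre of 11 are formed as mixtures; this is immaterial because that carbon becomes the C10 carbonyl in step 7.

Step 1
Reactants: 1 geraniol
Product: 2 (2S,3S)-2,3-epoxygeraniol
Conditions: t-BuOOH, Ti(OiPr)4 (cat.), L-(+)-diethyl tartrate (cat.), 4 Å molecular sieves, CH2Cl2, −20 °C
Reagents that add atoms: tert-butyl hydroperoxide, CC(C)(C)OO
Why: Sharpless asymmetric epoxidation, in which the titanium tartrate complex binds the allylic hydroxyl and with the L-(+)-tartrate should deliver oxygen to the face giving the (2S,3S) epoxide, fixing the later C11 centre and leaving the remote trisubstituted alkene untouched.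

Step 2
Reactants: 2 (2S,3S)-2,3-epoxygeraniol; 3 [2-(1,3-dioxan-2-yl)ethyl]magnesium bromide
Product: 4 (2R,3S)-2-[2-(1,3-dioxan-2-yl)ethyl]-3,7-dimethyloct-6-ene-1,3-diol
Conditions: 3 (3 equiv), CuI (10 mol %), THF, −30 → 0 °C; aqueous work-up
Reagents that add atoms: none
Why: Copper-catalysed Grignard opening of a 3,3-disubstituted 2,3-epoxy alcohol, in which the quaternary epoxide carbon is inaccessible so the alkyl group should attack the secondary carbon in an SN2 manner with inversion, setting the later C7 centre next to the retained tertiary carbinol.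

Step 3
Reactants: 4 (2R,3S)-2-[2-(1,3-dioxan-2-yl)ethyl]-3,7-dimethyloct-6-ene-1,3-diol; 5 1-(triphenylphosphoranylidene)propan-2-one
Product: 7 (3E,5R,6S)-5-[2-(1,3-dioxan-2-yl)ethyl]-6-hydroxy-6,10-dimethylundeca-3,9-dien-2-one, via hydroxy aldehyde 6 (not isolated)
Conditions: TEMPO (2,2,6,6-tetramethylpiperidin-1-oxyl, 10 mol %), PhI(OAc)2, CH2Cl2, rt; then 5, 40 °C
Reagents that add atoms: none
Why: Oxoammonium oxidation touches only the primary alcohol, and the in-situ Wittig reaction with the stabilised ylide should give the E enone while sparing the retro-aldol-prone β-hydroxy aldehyde an isolation, so the C7 centre is carried through unchanged.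

Step 4
Reactants: 7 (3E,5R,6S)-5-[2-(1,3-dioxan-2-yl)ethyl]-6-hydroxy-6,10-dimethylundeca-3,9-dien-2-one
Product: 8 (3E,5R,6S)-5-[2-(1,3-dioxan-2-yl)ethyl]-2,6,10-trimethylundeca-1,3,9-trien-6-ol
Conditions: Ph3PCH3Br, KOtBu, THF, 0 °C → rt
Reagents that add atoms: methyltriphenylphosphonium bromide (used as its ylide), C[P+](c1ccccc1)(c1ccccc1)c1ccccc1.[Br-]
Why: Wittig methylenation of the methyl ketone by fast 1,2-addition of the non-stabilised ylide converts the enone into the (E)-2-methyl-1,3-diene without touching the stereocentres.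

Step 5
Reactants: 8 (3E,5R,6S)-5-[2-(1,3-dioxan-2-yl)ethyl]-2,6,10-trimethylundeca-1,3,9-trien-6-ol
Product: 9 (5R,6S)-6-methyl-5-[(1E)-3-methylbuta-1,3-dien-1-yl]-6-(4-methylpent-3-en-1-yl)oxan-2-ol
Conditions: AcOH/THF/H2O, 45 °C
Reagents that add atoms: water, O
Why: Acid-catalysed acetal hydrolysis, assisted by the δ-hydroxyl, which traps the liberated aldehyde as a six-membered lactol, while the diene and the tertiary carbinol tolerate dilute acetic acid.

Step 6
Reactants: 9 (5R,6S)-6-methyl-5-[(1E)-3-methylbuta-1,3-dien-1-yl]-6-(4-methylpent-3-en-1-yl)oxan-2-ol; 10 vinylmagnesium bromide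
Product: 11 (6R,7S)-7,11-dimethyl-6-[(1E)-3-methylbuta-1,3-dien-1-yl]dodeca-1,10-diene-3,7-diol
Conditions: 10 (3 equiv), THF, 0 °C → rt
Reagents that add atoms: none
Why: Grignard addition to the lactol through its open hydroxy aldehyde form gives the allylic alcohol, whose new carbinol centre needs no control because it is oxidised in the next step.

Step 7
Reactants: 11 (6R,7S)-7,11-dimethyl-6-[(1E)-3-methylbuta-1,3-dien-1-yl]dodeca-1,10-diene-3,7-diol
Product: 13 (4R,4aS,8aS)-4-[(2S)-2-hydroxy-6-methylhept-5-en-2-yl]-6-methyl-3,4,4a,7,8,8a-hexahydronaphthalen-1(2H)-one, via trienone 12 (not isolated)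
Conditions: Dess–Martin periodinane, CH2Cl2, 0 °C → rt; then PhMe added, 70 °C
Reagents that add atoms: none
Why: Chemoselective oxidation of the secondary allylic alcohol gives a 1,7,9-decatrien-3-one that should undergo intramolecular Diels–Alder reaction through the endo transition state (tether carbonyl under the diene), giving the cis ring fusion at C1 and C6, with the bulky C7 substituent anti to the forming C1–C6 bond so that C6–H ends up trans to C7–H.

Step 8
Reactants: 13 (4R,4aS,8aS)-4-[(2S)-2-hydroxy-6-methylhept-5-en-2-yl]-6-methyl-3,4,4a,7,8,8a-hexahydronaphthalen-1(2H)-one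
Product: 14 (4R,4aS,8aS)-4-[(2S,5R)-5-chloro-2,6,6-trimethyloxan-2-yl]-6-methyl-3,4,4a,7,8,8a-hexahydronaphthalen-1(2H)-one
Conditions: N-chlorosuccinimide (1.05 equiv), Ph3P=S (10 mol %), CH2Cl2, −40 → 0 °C, dark
Reagents that add atoms: N-chlorosuccinimide, O=C1CCC(=O)N1Cl
Why: The Lewis-base-activated N-chloroimide transfers Cl+ to the electron-rich C14=C15 prenyl bond while the C11 hydroxyl engages the same alkene, so the C14–Cl and O–C15 bonds form anti through a chloriranium-like transition state. The closest known reaction type is the halonium-induced 6-endo etherification of 5-methylhex-4-en-1-ols to 3-halo-2,2-dimethyloxanes. The oxane closes in the 6-endo-trig mode because positive charge is best stabilised at the dimethyl-substituted C15 (Markovnikov opening), which should override the 5-exo alternative. C14 is controlled by the existing C11 centre: in the chair transition state chlorine is necessarily equatorial (anti to the forming O–C15 bond) and the bulky decalinyl group on C11 takes the equatorial site, leaving the C11 methyl axial, which leads to the trans (2S,5R) oxane. The step needs site selectivity over the C4=C5 ring alkene and over ene-type allylic chlorination; the tethered hydroxyl accelerates reaction at the prenyl group only, whereas the ring alkene has no internal nucleophile and is shielded by the folded cis-decalin. The C10 ketone should not enolise under these neutral, cold conditions.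

Step 9
Reactants: 14 (4R,4aS,8aS)-4-[(2S,5R)-5-chloro-2,6,6-trimethyloxan-2-yl]-6-methyl-3,4,4a,7,8,8a-hexahydronaphthalen-1(2H)-one; 15 (R)-2-methylpropane-2-sulfinamide
Product: 16 (R)-N-[(1E,4R,4aR,8aS)-4-[(2S,5R)-5-chloro-2,6,6-trimethyloxan-2-yl]-6-methyl-3,4,4a,7,8,8a-hexahydronaphthalen-1(2H)-ylidene]-2-methylpropane-2-sulfinamide
Conditions: Ti(OEt)4, THF, 60 °C
Reagents that add atoms: none
Why: Titanium-alkoxide-mediated condensation of the ketone with the sulfinamide gives the N-sulfinyl ketimine, whose sulfinyl group should sit anti to the branched C1, and the moderate temperature is chosen to keep the C1 centre of the cis fusion from equilibrating.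

Step 10
Reactants: 16 (R)-N-[(1E,4R,4aR,8aS)-4-[(2S,5R)-5-chloro-2,6,6-trimethyloxan-2-yl]-6-methyl-3,4,4a,7,8,8a-hexahydronaphthalen-1(2H)-ylidene]-2-methylpropane-2-sulfinamide
Product: 17 (R)-N-[(1R,4R,4aR,8aS)-4-[(2S,5R)-5-chloro-2,6,6-trimethyloxan-2-yl]-1,6-dimethyl-1,2,3,4,4a,7,8,8a-octahydronaphthalen-1-yl]-2-methylpropane-2-sulfinamide
Conditions: AlMe3, PhMe, −78 °C; then MeLi, −78 °C
Reagents that add atoms: methyllithium, [Li]C
Why: 1,2-Addition of methyllithium to the AlMe3-activated sulfinyl ketimine should outrun α-deprotonation, and the methyl group should enter from the convex face anti to the axial C1–C2 bond, the same face that the (R)-sulfinyl group selects in the chelated six-membered transition state, which sets C10 with methyl on the convex face and nitrogen equatorial.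

Step 11
Reactants: 17 (R)-N-[(1R,4R,4aR,8aS)-4-[(2S,5R)-5-chloro-2,6,6-trimethyloxan-2-yl]-1,6-dimethyl-1,2,3,4,4a,7,8,8a-octahydronaphthalen-1-yl]-2-methylpropane-2-sulfinamide
Product: 18 (1R,4R,4aR,8aS)-4-[(2S,5R)-5-chloro-2,6,6-trimethyloxan-2-yl]-1,6-dimethyl-1,2,3,4,4a,7,8,8a-octahydronaphthalen-1-amine
Conditions: HCl (4 M in dioxane), MeOH, 0 °C; then aq. NaOH
Reagents that add atoms: none
Why: Acidic methanolysis cleaves the N–S bond of the sulfinamide under conditions that leave the oxane ether, the secondary chloride and the ring alkene intact.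

Step 12
Reactants: 18 (1R,4R,4aR,8aS)-4-[(2S,5R)-5-chloro-2,6,6-trimethyloxan-2-yl]-1,6-dimethyl-1,2,3,4,4a,7,8,8a-octahydronaphthalen-1-amine
Product: 19 N-[(1R,4R,4aR,8aS)-4-[(2S,5R)-5-chloro-2,6,6-trimethyloxan-2-yl]-1,6-dimethyl-1,2,3,4,4a,7,8,8a-octahydronaphthalen-1-yl]formamide
Conditions: acetic formic anhydride, THF, 0 °C → rt
Reagents that add atoms: acetic formic anhydride, CC(=O)OC=O
Why: N-Formylation of the hindered tert-alkyl amine with the mixed anhydride, which transfers the more electrophilic formyl group and creates no new stereocentre.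

Compound list
1 | geraniol | CC(C)=CCC/C(C)=C/CO | starting material
2 | (2S,3S)-2,3-epoxygeraniol | OC[C@@H]1O[C@@]1(C)CCC=C(C)C | intermediate
3 | [2-(1,3-dioxan-2-yl)ethyl]magnesium bromide | Br[Mg]CCC1OCCCO1 | starting material
4 | (2R,3S)-2-[2-(1,3-dioxan-2-yl)ethyl]-3,7-dimethyloct-6-ene-1,3-diol | OC[C@@H](CCC1OCCCO1)[C@@](C)(O)CCC=C(C)C | intermediate
5 | 1-(triphenylphosphoranylidene)propan-2-one | CC(=O)C=P(c1ccccc1)(c1ccccc1)c1ccccc1 | starting material
6 | (2S,3S)-2-[2-(1,3-dioxan-2-yl)ethyl]-3-hydroxy-3,7-dimethyloct-6-enal (hydroxy aldehyde, not isolated) | O=C[C@@H](CCC1OCCCO1)[C@@](C)(O)CCC=C(C)C | intermediate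
7 | (3E,5R,6S)-5-[2-(1,3-dioxan-2-yl)ethyl]-6-hydroxy-6,10-dimethylundeca-3,9-dien-2-one | CC(=O)/C=C/[C@@H](CCC1OCCCO1)[C@@](C)(O)CCC=C(C)C | intermediate
8 | (3E,5R,6S)-5-[2-(1,3-dioxan-2-yl)ethyl]-2,6,10-trimethylundeca-1,3,9-trien-6-ol | C=C(C)/C=C/[C@@H](CCC1OCCCO1)[C@@](C)(O)CCC=C(C)C | intermediate
9 | (5R,6S)-6-methyl-5-[(1E)-3-methylbuta-1,3-dien-1-yl]-6-(4-methylpent-3-en-1-yl)oxan-2-ol (anomeric mixture) | OC1CC[C@H](/C=C/C(C)=C)[C@](C)(CCC=C(C)C)O1 | intermediate
10 | vinylmagnesium bromide | C=C[Mg]Br | starting material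
11 | (6R,7S)-7,11-dimethyl-6-[(1E)-3-methylbuta-1,3-dien-1-yl]dodeca-1,10-diene-3,7-diol (epimers at C3) | C=CC(O)CC[C@H](/C=C/C(C)=C)[C@@](C)(O)CCC=C(C)C | intermediate
12 | (6R,7S)-7-hydroxy-7,11-dimethyl-6-[(1E)-3-methylbuta-1,3-dien-1-yl]dodeca-1,10-dien-3-one (trienone, not isolated) | C=CC(=O)CC[C@H](/C=C/C(C)=C)[C@@](C)(O)CCC=C(C)C | intermediate
13 | (4R,4aS,8aS)-4-[(2S)-2-hydroxy-6-methylhept-5-en-2-yl]-6-methyl-3,4,4a,7,8,8a-hexahydronaphthalen-1(2H)-one | CC1=C[C@H]2[C@H]([C@@](C)(O)CCC=C(C)C)CCC(=O)[C@H]2CC1 | intermediate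
14 | (4R,4aS,8aS)-4-[(2S,5R)-5-chloro-2,6,6-trimethyloxan-2-yl]-6-methyl-3,4,4a,7,8,8a-hexahydronaphthalen-1(2H)-one | CC1=C[C@H]2[C@H]([C@]3(C)CC[C@@H](Cl)C(C)(C)O3)CCC(=O)[C@H]2CC1 | intermediate
15 | (R)-2-methylpropane-2-sulfinamide | CC(C)(C)[S@@](=O)N | starting material
16 | (R)-N-[(1E,4R,4aR,8aS)-4-[(2S,5R)-5-chloro-2,6,6-trimethyloxan-2-yl]-6-methyl-3,4,4a,7,8,8a-hexahydronaphthalen-1(2H)-ylidene]-2-methylpropane-2-sulfinamide | CC1=C[C@H]2[C@H]([C@]3(C)CC[C@@H](Cl)C(C)(C)O3)CC/C(=N\[S@](=O)C(C)(C)C)[C@H]2CC1 | intermediate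
17 | (R)-N-[(1R,4R,4aR,8aS)-4-[(2S,5R)-5-chloro-2,6,6-trimethyloxan-2-yl]-1,6-dimethyl-1,2,3,4,4a,7,8,8a-octahydronaphthalen-1-yl]-2-methylpropane-2-sulfinamide | CC1=C[C@H]2[C@H]([C@]3(C)CC[C@@H](Cl)C(C)(C)O3)CC[C@@](C)(N[S@](=O)C(C)(C)C)[C@H]2CC1 | intermediate
18 | (1R,4R,4aR,8aS)-4-[(2S,5R)-5-chloro-2,6,6-trimethyloxan-2-yl]-1,6-dimethyl-1,2,3,4,4a,7,8,8a-octahydronaphthalen-1-amine | CC1=C[C@H]2[C@H]([C@]3(C)CC[C@@H](Cl)C(C)(C)O3)CC[C@@](C)(N)[C@H]2CC1 | intermediate
19 | N-[(1R,4R,4aR,8aS)-4-[(2S,5R)-5-chloro-2,6,6-trimethyloxan-2-yl]-1,6-dimethyl-1,2,3,4,4a,7,8,8a-octahydronaphthalen-1-yl]formamide | CC1=C[C@H]2[C@H]([C@]3(C)CC[C@@H](Cl)C(C)(C)O3)CC[C@@](C)(NC=O)[C@H]2CC1 | target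

Total step count: 12. Longest linear sequence: 12 steps, from geraniol.

Steps most likely to fail

Step 8. Cl+ may be diverted into ene-type allylic chlorination of the prenyl unit or into attack on the C4=C5 alkene, the closure may leak into the 5-exo mode, and facial discrimination in the chair may be incomplete. The fallback replaces the stoichiometric N-chloro reagent by biocatalytic oxidation of chloride. A vanadium-dependent chloroperoxidase (Na3VO4-loaded enzyme, KCl, slowly fed H2O2, citrate buffer pH 5, t-BuOH co-solvent) produces hypochlorite only at a very low stationary concentration, and enzymes of this class are known to convert prenyl groups with a pendant oxygen nucleophile into 3-chloro-2,2-dimethyloxanes. This fallback sets out from 13 and comes back to the route at 14 without any new intermediate (F0).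

Step 9. The hot titanium-mediated condensation may erode the cis ring fusion by enolisation or imine–enamine tautomerism at C1, and the hindered carbonyl may condense incompletely. The fallback sets out from 14 and avoids equilibrating conditions. Buffered oximation at room temperature (NH2OH·HCl, NaOAc, MeOH) gives the oxime F1. Ph2PCl and Et3N in CH2Cl2 at −40 °C → rt convert it, through rearrangement of the O-phosphinite, into the N-diphenylphosphinoyl ketimine F2. MeMgBr in PhMe at −40 °C should add from the convex face to give the phosphinamide F3. Cleavage of the P–N bond with HCl in MeOH brings the route back at amine 18.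

Step 3. The β-hydroxy aldehyde may undergo retro-aldol cleavage, β-elimination or epimerisation at C7 before the slow olefination of the hindered carbonyl. The fallback sets out from diol 4 and masks the tertiary hydroxyl. Et3SiOTf and 2,6-lutidine give the bis(triethylsilyl) ether F4. Swern oxidation, which converts a primary triethylsilyl ether directly into the aldehyde, gives the protected aldehyde F5. Wittig reaction with 5 gives the protected enone F6, and methylenation (Ph3PCH3Br, KOtBu) gives the protected diene F7. Aqueous HCl in THF then removes the silyl ether together with the acetal and returns the route at lactol 9.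

Further compounds
F0 | step 8 | none | none
F1 | step 9 | (4R,4aR,8aS)-4-[(2S,5R)-5-chloro-2,6,6-trimethyloxan-2-yl]-6-methyl-3,4,4a,7,8,8a-hexahydronaphthalen-1(2H)-one oxime | CC1=C[C@H]2[C@H]([C@]3(C)CC[C@@H](Cl)C(C)(C)O3)CCC(=NO)[C@H]2CC1
F2 | step 9 | N-[(4R,4aR,8aS)-4-[(2S,5R)-5-chloro-2,6,6-trimethyloxan-2-yl]-6-methyl-3,4,4a,7,8,8a-hexahydronaphthalen-1(2H)-ylidene]-P,P-diphenylphosphinic amide | CC1=C[C@H]2[C@H]([C@]3(C)CC[C@@H](Cl)C(C)(C)O3)CCC(=NP(=O)(c4ccccc4)c5ccccc5)[C@H]2CC1
F3 | step 9 | N-[(1R,4R,4aR,8aS)-4-[(2S,5R)-5-chloro-2,6,6-trimethyloxan-2-yl]-1,6-dimethyl-1,2,3,4,4a,7,8,8a-octahydronaphthalen-1-yl]-P,P-diphenylphosphinic amide | CC1=C[C@H]2[C@H]([C@]3(C)CC[C@@H](Cl)C(C)(C)O3)CC[C@@](C)(NP(=O)(c4ccccc4)c5ccccc5)[C@H]2CC1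
F4 | step 3 | bis(triethylsilyl) ether of diol 4 | CC[Si](CC)(CC)OC[C@@H](CCC1OCCCO1)[C@@](C)(O[Si](CC)(CC)CC)CCC=C(C)C
F5 | step 3 | (2S,3S)-2-[2-(1,3-dioxan-2-yl)ethyl]-3,7-dimethyl-3-(triethylsilyloxy)oct-6-enal | O=C[C@@H](CCC1OCCCO1)[C@@](C)(O[Si](CC)(CC)CC)CCC=C(C)C
F6 | step 3 | triethylsilyl ether of enone 7 | CC(=O)/C=C/[C@@H](CCC1OCCCO1)[C@@](C)(O[Si](CC)(CC)CC)CCC=C(C)C
F7 | step 3 | triethylsilyl ether of diene 8 | C=C(C)/C=C/[C@@H](CCC1OCCCO1)[C@@](C)(O[Si](CC)(CC)CC)CCC=C(C)C
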